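**Retrosynthetic overview**

1. Target 17 ⇐ global hydrogenolysis (four O-benzyl groups and the C5–O bond) ⇐ tetralone 15. Target numbering: ring A = C1–C4, C4a, C8a; ring B = C4a, C5 (CH2), C6, C7, C8 (CH–aryl), C8a.
2. Key disconnection, both bonds in one flask: C4a–C5 and C8a–C8. Aryllithium 13 (from bromide 12) is acylated by γ-aryl-γ-butyrolactone 11 (C5 = lactone carbonyl); acid then ionizes the benzylic C8–O bond and the ring A carbon ortho to the new ketone closes ring B.
3. Enabling feature: C5 and C8 sit on the adjacent ring A carbons C4a and C8a. C4a is para to the C2 oxygen, so it can be the C–Br carbon of O-benzyl-4-bromoguaiacol; C8a is para to the C3 methoxy group, the activated free position. C5 tolerates a carbonyl (removed in steps 8 and 9) and C8 is benzylic to an oxygen-rich aryl ring, so C5–C8 can be held as a temporary lactone ring that acts as a 1,4-dielectrophile.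
4. Lactone 11 ⇐ trans-alkylation with benzyl chloromethyl ether (C6) ⇐ acid reduction and O-benzylation ⇐ Evans syn-aldol/lactonization of succinate imide 3 with aldehyde 4 (C7).
5. Ring order: temporary lactone (step 2), then ring B (step 7); ring A and the pendant ring come from 12 and 4.

Key step: step 7

Remark on the chemistry: the aryl-bearing lactone carbon of 6–11 (the future C8) becomes a planar cation in step 7, so its configuration, written as the syn-aldol should deliver it, and any epimerization there before step 7 do not affect the target.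

**Route**

Step 1
Reactants: 1 (S)-4-benzyl-1,3-oxazolidin-2-one; 2 methyl 4-chloro-4-oxobutanoate
Product: 3 methyl 4-[(4S)-4-benzyl-2-oxo-1,3-oxazolidin-3-yl]-4-oxobutanoate
Conditions: n-BuLi, THF, −78 °C; then 2, −78 → 0 °C
Reagents that add atoms: none
Why: N-acylation of the lithiated oxazolidinone by the acid chloride (standard imide formation), the acid chloride reacting in preference to the methyl ester; no stereocenter is formed.

Step 2
Reactants: 3 methyl 4-[(4S)-4-benzyl-2-oxo-1,3-oxazolidin-3-yl]-4-oxobutanoate; 4 4-(benzyloxy)-3,5-dimethoxybenzaldehyde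
Product: 6 (4S)-4-benzyl-3-{[(2S,3S)-2-[4-(benzyloxy)-3,5-dimethoxyphenyl]-5-oxooxolan-3-yl]carbonyl}-1,3-oxazolidin-2-one, via aldol adduct 5 (not isolated)
Conditions: Bu2BOTf, i-Pr2NEt, CH2Cl2, −78 → 0 °C; 4, −78 → 0 °C; pH 7 buffer, MeOH, H2O2, 0 °C; then PPTS (cat.), CH2Cl2, 23 °C
Reagents that add atoms: none
Why: Evans syn-aldol reaction, in which the Z-boron enolate of the imide (not of the less acidic ester) should add to 4 through a chair-like Zimmerman–Traxler transition state on the face away from the benzyl group, setting the (S) center next to the imide (C7 of the target) and the (S) carbinol center, after which the γ-hydroxy ester lactonizes to the trans lactone with loss of methanol.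

Step 3
Reactants: 6 (4S)-4-benzyl-3-{[(2S,3S)-2-[4-(benzyloxy)-3,5-dimethoxyphenyl]-5-oxooxolan-3-yl]carbonyl}-1,3-oxazolidin-2-one
Product: 8 (2S,3S)-2-[4-(benzyloxy)-3,5-dimethoxyphenyl]-5-oxooxolane-3-carboxylic acid, via peroxy acid 7 (not isolated)
Conditions: LiOH·H2O, H2O2, THF/H2O, 0 °C; Na2SO3; then 1 M HCl
Reagents that add atoms: hydrogen peroxide, OO
Why: Lithium hydroperoxide should cleave the exocyclic imide carbonyl selectively (oxazolidinone auxiliary removal), sulfite reduces the peroxy acid, any opened lactone recloses on acidification and the auxiliary is recovered; no stereocenter is touched.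

Step 4
Reactants: 8 (2S,3S)-2-[4-(benzyloxy)-3,5-dimethoxyphenyl]-5-oxooxolane-3-carboxylic acid
Product: 9 (4R,5S)-5-[4-(benzyloxy)-3,5-dimethoxyphenyl]-4-(hydroxymethyl)oxolan-2-one
Conditions: BH3·SMe2, THF, 0 → 23 °C; aqueous work-up
Reagents that add atoms: none
Why: Chemoselective borane reduction of a carboxylic acid (through the acyloxyborane) in the presence of a γ-lactone; no stereocenter is touched.

Step 5
Reactants: 9 (4R,5S)-5-[4-(benzyloxy)-3,5-dimethoxyphenyl]-4-(hydroxymethyl)oxolan-2-one
Product: 10 (4R,5S)-4-[(benzyloxy)methyl]-5-[4-(benzyloxy)-3,5-dimethoxyphenyl]oxolan-2-one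
Conditions: benzyl 2,2,2-trichloroacetimidate, TfOH (cat.), CH2Cl2/cyclohexane, 0 → 23 °C
Reagents that add atoms: benzyl 2,2,2-trichloroacetimidate, ClC(Cl)(Cl)C(=N)OCc1ccccc1
Why: Acid-catalyzed O-benzylation with a trichloroacetimidate avoids the alkoxide that would translactonize, and reversible ionization at the benzylic lactone carbon is harmless because that center is set anew in step 7.

Step 6
Reactants: 10 (4R,5S)-4-[(benzyloxy)methyl]-5-[4-(benzyloxy)-3,5-dimethoxyphenyl]oxolan-2-one
Product: 11 (3R,4R,5S)-3,4-bis[(benzyloxy)methyl]-5-[4-(benzyloxy)-3,5-dimethoxyphenyl]oxolan-2-one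
Conditions: LiN(SiMe3)2, THF, −78 °C; benzyl chloromethyl ether, −78 → −30 °C
Reagents that add atoms: benzyl chloromethyl ether, ClCOCc1ccccc1
Why: Alkylation of the lithium lactone enolate should occur anti to the neighbouring benzyloxymethyl group (1,2-induction in the five-membered ring), giving the 3,4-trans lactone and with it C6 of the target.

Step 7
Reactants: 11 (3R,4R,5S)-3,4-bis[(benzyloxy)methyl]-5-[4-(benzyloxy)-3,5-dimethoxyphenyl]oxolan-2-one; 12 1-(benzyloxy)-4-bromo-2-methoxybenzene
Product: 15 (2R,3R,4S)-6-(benzyloxy)-2,3-bis[(benzyloxy)methyl]-4-[4-(benzyloxy)-3,5-dimethoxyphenyl]-7-methoxy-3,4-dihydronaphthalen-1(2H)-one, via aryllithium 13 (not isolated), via hydroxy ketone 14 (not isolated)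
Conditions: 12, n-BuLi, THF, −78 °C; 11, −78 °C; then CF3CO2H (excess), CH2Cl2, −78 → 0 °C
Reagents that add atoms: none
Why: Bromine–lithium exchange turns 12 into aryllithium 13, whose C–Li carbon (para to the benzyloxy oxygen, the future C4a) adds once to the lactone carbonyl of 11 (future C5) to give a lactolate that persists at −78 °C and becomes γ-hydroxy ketone 14 on acidification; CF3CO2H then ionizes the benzylic C–O bond (future C8) to a cation stabilized by the 4-benzyloxy-3,5-dimethoxyphenyl ring, and the ring A carbon ortho to the new acyl group and para to the methoxy group (future C8a) attacks it with loss of water. The closest known reaction types are the acylation of aryllithiums by γ-lactones (lactol formation for C-aryl glycosides) and the acid-mediated cyclization of benzylic alcohols onto alkoxyaryl ketones or onto the electron-rich ring of hydroxylated seco-lignans, which gives 4-aryl-1-tetralones and aryltetralin lignans. Ring B closes as a six-membered cationic Friedel–Crafts alkylation, 6-endo with respect to the arene bond C4a–C8a that ends up in the new ring. The new stereocenter C8 is controlled by C7: in the half-chair transition state the pendant aryl group and the C7 benzyloxymethyl group should both sit pseudo-equatorial, giving the 7,8-trans product, while C6 next to the ketone is already trans and at its thermodynamic configuration. The step needs mono-addition (secured by the persistent tetrahedral lactolate), closure para to the methoxy group (the other ortho position lies between the acyl and methoxy groups and is not para to an oxygen) and survival of the benzyl ethers (short exposure to CF3CO2H at or below 0 °C).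

Step 8
Reactants: 15 (2R,3R,4S)-6-(benzyloxy)-2,3-bis[(benzyloxy)methyl]-4-[4-(benzyloxy)-3,5-dimethoxyphenyl]-7-methoxy-3,4-dihydronaphthalen-1(2H)-one
Product: 16 (2R,3R,4S)-6-(benzyloxy)-2,3-bis[(benzyloxy)methyl]-4-[4-(benzyloxy)-3,5-dimethoxyphenyl]-7-methoxy-1,2,3,4-tetrahydronaphthalen-1-ol (both C1 epimers)
Conditions: NaBH4, MeOH/THF, 0 °C
Reagents that add atoms: none
Why: Hydride reduction of the aryl ketone (NaBH4 reduction) removes the β-alkoxy ketone before the acidic hydrogenolysis, and the new carbinol center is of no consequence because it is removed in step 9.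

Step 9
Reactants: 16 (2R,3R,4S)-6-(benzyloxy)-2,3-bis[(benzyloxy)methyl]-4-[4-(benzyloxy)-3,5-dimethoxyphenyl]-7-methoxy-1,2,3,4-tetrahydronaphthalen-1-ol
Product: 17 5-methoxy-(+)-isolariciresinol, (6R,7R,8S)-8-(4-hydroxy-3,5-dimethoxyphenyl)-6,7-bis(hydroxymethyl)-3-methoxy-5,6,7,8-tetrahydronaphthalen-2-ol
Conditions: H2 (1–3 atm), Pd(OH)2/C, EtOH/EtOAc, AcOH (cat.), 23 °C
Reagents that add atoms: none
Why: Catalytic hydrogenolysis should cleave the four benzyl ethers and, acid-assisted, the benzylic C–OH bond para to the freed phenol, leaving the diarylmethine C–C bonds and the three stereocenters untouched.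

**Compound list**

1 | (S)-4-benzyl-1,3-oxazolidin-2-one | O=C1N[C@@H](Cc2ccccc2)CO1 | starting material
2 | methyl 4-chloro-4-oxobutanoate | COC(=O)CCC(Cl)=O | starting material
3 | methyl 4-[(4S)-4-benzyl-2-oxo-1,3-oxazolidin-3-yl]-4-oxobutanoate | COC(=O)CCC(=O)N1[C@@H](Cc2ccccc2)COC1=O | intermediate
4 | 4-(benzyloxy)-3,5-dimethoxybenzaldehyde | COc1cc(C=O)cc(OC)c1OCc1ccccc1 | starting material
5 | methyl (3S)-3-{(S)-[4-(benzyloxy)-3,5-dimethoxyphenyl](hydroxy)methyl}-4-[(4S)-4-benzyl-2-oxo-1,3-oxazolidin-3-yl]-4-oxobutanoate (aldol adduct) | COC(=O)C[C@H](C(=O)N1[C@@H](Cc2ccccc2)COC1=O)[C@H](O)c1cc(OC)c(OCc2ccccc2)c(OC)c1 | intermediate (not isolated)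
6 | (4S)-4-benzyl-3-{[(2S,3S)-2-[4-(benzyloxy)-3,5-dimethoxyphenyl]-5-oxooxolan-3-yl]carbonyl}-1,3-oxazolidin-2-one | O=C1O[C@H](c2cc(OC)c(OCc3ccccc3)c(OC)c2)[C@@H](C(=O)N2[C@@H](Cc3ccccc3)COC2=O)C1 | intermediate
7 | (2S,3S)-2-[4-(benzyloxy)-3,5-dimethoxyphenyl]-5-oxooxolane-3-carboperoxoic acid (peroxy acid) | O=C1O[C@H](c2cc(OC)c(OCc3ccccc3)c(OC)c2)[C@@H](C(=O)OO)C1 | intermediate (not isolated)
8 | (2S,3S)-2-[4-(benzyloxy)-3,5-dimethoxyphenyl]-5-oxooxolane-3-carboxylic acid | O=C1O[C@H](c2cc(OC)c(OCc3ccccc3)c(OC)c2)[C@@H](C(=O)O)C1 | intermediate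
9 | (4R,5S)-5-[4-(benzyloxy)-3,5-dimethoxyphenyl]-4-(hydroxymethyl)oxolan-2-one | O=C1O[C@H](c2cc(OC)c(OCc3ccccc3)c(OC)c2)[C@@H](CO)C1 | intermediate
10 | (4R,5S)-4-[(benzyloxy)methyl]-5-[4-(benzyloxy)-3,5-dimethoxyphenyl]oxolan-2-one | O=C1O[C@H](c2cc(OC)c(OCc3ccccc3)c(OC)c2)[C@@H](COCc2ccccc2)C1 | intermediate
11 | (3R,4R,5S)-3,4-bis[(benzyloxy)methyl]-5-[4-(benzyloxy)-3,5-dimethoxyphenyl]oxolan-2-one | O=C1O[C@H](c2cc(OC)c(OCc3ccccc3)c(OC)c2)[C@@H](COCc2ccccc2)[C@@H]1COCc1ccccc1 | intermediate
12 | 1-(benzyloxy)-4-bromo-2-methoxybenzene | COc1cc(Br)ccc1OCc1ccccc1 | starting material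
13 | [4-(benzyloxy)-3-methoxyphenyl]lithium (aryllithium) | [Li]c1ccc(OCc2ccccc2)c(OC)c1 | intermediate (not isolated)
14 | (2R,3R,4S)-2,3-bis[(benzyloxy)methyl]-4-[4-(benzyloxy)-3,5-dimethoxyphenyl]-1-[4-(benzyloxy)-3-methoxyphenyl]-4-hydroxybutan-1-one (hydroxy ketone, in equilibrium with its cyclic hemiketal) | O=C(c1ccc(OCc2ccccc2)c(OC)c1)[C@@H](COCc1ccccc1)[C@H](COCc1ccccc1)[C@H](O)c1cc(OC)c(OCc2ccccc2)c(OC)c1 | intermediate (not isolated)
15 | (2R,3R,4S)-6-(benzyloxy)-2,3-bis[(benzyloxy)methyl]-4-[4-(benzyloxy)-3,5-dimethoxyphenyl]-7-methoxy-3,4-dihydronaphthalen-1(2H)-one | COc1cc2c(cc1OCc1ccccc1)[C@H](c1cc(OC)c(OCc3ccccc3)c(OC)c1)[C@@H](COCc1ccccc1)[C@H](COCc1ccccc1)C2=O | intermediate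
16 | (2R,3R,4S)-6-(benzyloxy)-2,3-bis[(benzyloxy)methyl]-4-[4-(benzyloxy)-3,5-dimethoxyphenyl]-7-methoxy-1,2,3,4-tetrahydronaphthalen-1-ol (both C1 epimers) | COc1cc2c(cc1OCc1ccccc1)[C@H](c1cc(OC)c(OCc3ccccc3)c(OC)c1)[C@@H](COCc1ccccc1)[C@H](COCc1ccccc1)C2O | intermediate
17 | 5-methoxy-(+)-isolariciresinol, (6R,7R,8S)-8-(4-hydroxy-3,5-dimethoxyphenyl)-6,7-bis(hydroxymethyl)-3-methoxy-5,6,7,8-tetrahydronaphthalen-2-ol | COc1cc2c(cc1O)[C@H](c1cc(OC)c(O)c(OC)c1)[C@@H](CO)[C@H](CO)C2 | target

**Step count and risks**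

Total steps: 9. Longest linear sequence: 9 steps (1 and 2 to 17).

Steps most likely to fail:

1. Step 7. The ring closure onto the acyl-substituted ring A may be slow. That would allow loss of a proton next to the cation (alkene formation and erosion of the configuration at C7), loss of benzyl alcohol next to the ketone, or enolization of the lactone by the aryllithium in place of addition. Fallback: it sets out from 14, which is isolated (largely as its cyclic hemiketal) when the adduct of 13 and 11 is quenched with aqueous NH4Cl instead of acid. Condensation with 4-methylbenzenesulfonohydrazide should give the tosylhydrazone F1. Reduction with catecholborane followed by NaOAc·3H2O removes the carbonyl group and should give the seco alcohol F2, in which ring A is no longer deactivated. CF3CO2H in CH2Cl2 then effects the classical cyclization of the benzylic alcohol onto the electron-rich ring (trans by the same half-chair argument) to give the tetra-O-benzyl ether F3. Hydrogenolysis of F3 (H2, Pd/C) comes back to the route at 17.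

2. Step 6. Proton transfer with double alkylation, elimination, or insufficient facial selectivity may intervene, because the aryl group lies on the face the electrophile must approach. Fallback: it sets out from 10, which is submitted to the annulation of step 7 with 13 to give the tetralone F4, still lacking the carbon substituent at C6 of the target. Its lithium enolate (LiN(SiMe3)2, THF, −78 °C) is then alkylated with benzyl chloromethyl ether anti to the neighbouring benzyloxymethyl group, which comes back to the route at 15.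

3. Step 9. The hydrogenolysis may stop at the benzylic alcohol, or acid may induce dehydration next to C6. Fallback: it sets out from 16. Neutral hydrogenolysis (H2, Pd/C, EtOAc/EtOH, no acid) should remove only the benzyl ethers and give the pentaol F5. Ionic deoxygenation (Et3SiH, CF3CO2H, CH2Cl2, 0 °C), which passes through the p-quinone methide of ring A, then removes the benzylic hydroxyl group and comes back to the route at 17.

Further compounds
F1 | step 7 | 4-methylbenzenesulfonylhydrazone of hydroxy ketone 14 | Cc1ccc(cc1)S(=O)(=O)NN=C(c1ccc(OCc2ccccc2)c(OC)c1)[C@@H](COCc1ccccc1)[C@H](COCc1ccccc1)[C@H](O)c1cc(OC)c(OCc2ccccc2)c(OC)c1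
F2 | step 7 | (1S,2R,3R)-2,3-bis[(benzyloxy)methyl]-4-[4-(benzyloxy)-3-methoxyphenyl]-1-[4-(benzyloxy)-3,5-dimethoxyphenyl]butan-1-ol | COc1cc(C[C@@H](COCc2ccccc2)[C@H](COCc2ccccc2)[C@H](O)c2cc(OC)c(OCc3ccccc3)c(OC)c2)ccc1OCc1ccccc1
F3 | step 7 | (1S,2R,3R)-7-(benzyloxy)-2,3-bis[(benzyloxy)methyl]-1-[4-(benzyloxy)-3,5-dimethoxyphenyl]-6-methoxy-1,2,3,4-tetrahydronaphthalene | COc1cc2c(cc1OCc1ccccc1)[C@H](c1cc(OC)c(OCc3ccccc3)c(OC)c1)[C@@H](COCc1ccccc1)[C@H](COCc1ccccc1)C2
F4 | step 6 | (3S,4S)-6-(benzyloxy)-3-[(benzyloxy)methyl]-4-[4-(benzyloxy)-3,5-dimethoxyphenyl]-7-methoxy-3,4-dihydronaphthalen-1(2H)-one | COc1cc2c(cc1OCc1ccccc1)[C@H](c1cc(OC)c(OCc3ccccc3)c(OC)c1)[C@@H](COCc1ccccc1)CC2=O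
F5 | step 9 | (6R,7R,8S)-8-(4-hydroxy-3,5-dimethoxyphenyl)-6,7-bis(hydroxymethyl)-3-methoxy-5,6,7,8-tetrahydronaphthalene-2,5-diol (both C5 epimers) | COc1cc2c(cc1O)[C@H](c1cc(OC)c(O)c(OC)c1)[C@@H](CO)[C@H](CO)C2O
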